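At 25 h the flask is asked who holds most of the charged starting material. I turn that round: what would have to be true for starting material to lead isomer of the product A?

| setting | theta | delta | flask |
|---|---|---|---|
| starting material | 0.034 M | 0.034 M | 0.034 M |
| coupling partner | 0.102 M | 0.051 M | 0.102 M |
| remark | the very flask that is asked about, followed so far | run made earlier |  |
| time |  |  | 25 h |

| run | time / h | starting material / % | isomer of the product A / % | isomer of the product B / % | target / % |
|---|---|---|---|---|---|
| theta | 0.833 | 69.9 | 12.4 | 0 | 20.1 |
| theta | 2.50 | 42.7 | 25.0 | 0 | 33.6 |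
| theta | 4.00 | 34.5 | 30.9 | 2.6 | 33.6 |
| theta | 6.00 | 33.2 | 32.8 | 5.5 | 30.2 |
| theta | 10.0 | 28.0 | 40.4 | 6.9 | 26.7 |
| theta | 12.0 | 28.3 | 40.6 | 8.4 | 22.9 |
| delta | 0.833 | 82.0 | 4.7 | 0 | 12.1 |
| delta | 1.33 | 75.4 | 8.0 | 1.9 | 15.5 |
| delta | 2.00 | 68.3 | 12.9 | 0.4 | 18.7 |
| delta | 4.00 | 57.8 | 17.4 | 1.0 | 22.2 |
| delta | 6.00 | 53.0 | 21.4 | 4.6 | 21.7 |
| delta | 10.0 | 48.9 | 25.9 | 7.0 | 19.8 |

(readings scatter by 1 percentage point)

* where most of what was charged as starting material, at 25 h is found (starting material / isomer of the product A / target / isomer of the product B)
* the largest share itself, whichever of these holds it, in percent of the starting material charged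

I follow isomer of the product A over starting material, which I call the holding ratio; starting material leads where this ratio stands below one. In the theta run the holding ratio reads 1.44 at 10.0 h and 1.43 at 12.0 h. The delta run, with half the coupling partner, reads a lower 0.530 at 10.0 h. For starting material to lead this flask, the ratio must drop below one, which is a fall to 0.697 of its reading at 12.0 h.

The forecast says isomer of the product A at 48%, on the ground that “that material funnels slowly into A”. I agree on the species. But its 48 beside 23 of starting material needs the ratio to rise, so I stay near 40.6%, lower than its share.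

This flask gives isomer of the product A at 40.5%, with starting material at 28.8%, a ratio of 1.41.

    coupling partner → decomposition product (k = 2.37 × 10⁻⁷ min⁻¹)
    starting material + coupling partner ⇌ isomer of the product A (K = 26.3 M⁻¹, k = 0.0316 M⁻¹ min⁻¹)
    coupling partner → decomposed reagent (k = 2.83 × 10⁻⁴ min⁻¹)
    starting material + coupling partner ⇌ target (K = 13.0 M⁻¹, k = 0.0574 M⁻¹ min⁻¹)
    target ⇌ isomer of the product B (K = 0.960, k = 4.79 × 10⁻⁴ min⁻¹)

The holding ratio in this flask stands at 0.980 of the reading at 12.0 h, above the 0.697 needed, while coupling partner went from 60.9% of its charge at 12.5 h to 49.5% at 25.0 h. This flask is not at rest. Left until 2.5 d, this flask has coupling partner at 29.6%, and starting material at 37.7% leads isomer of the product A at 32.8%, a holding ratio at 0.606 of the reading at 12.0 h, below 0.697. At ten times the time, coupling partner is down to 4.44%, isomer of the product A to 10.3%, and starting material is back at 79.0%.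

(The readings were generated by integration with made-up constants; noise was put on by code.)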